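Locants used throughout: decalin carbons C1–C10, with C1 carrying the arylalkyl arm, C4 the ring carbinol carbon, C5/C10 the ring fusion (methyl on C10) and C7 carrying the 2-hydroxypropan-2-yl group. Ring A is C1–C5 plus C10, ring B is C5–C10, C1′ is the benzylic carbon, and β is the face of the C10 methyl group.

## The problem

Target 30 is a trans-fused decalin with an angular methyl at C10, an axial tertiary hydroxyl at C4 (β, 1,3-diaxial to that methyl), a β (equatorial) 2-hydroxypropan-2-yl group at C7 and, at C1, an α (axial) CH(isobutyl)aryl arm whose arene is a fully substituted 3,5-diformylphloroglucinol. There are six stereocentres, five in the rings (C1, C4, C5, C7, C10) and one outside (C1′). C10 is quaternary and can relay its configuration to C5 (thermodynamic trans fusion), to C4 (a nucleophile avoids the axial methyl) and to C7 (hydrogen arrives on the face away from it). C1 has to be placed anti to the methyl on a carbon next to the quaternary centre, and C1′ is acyclic, so it needs a cyclic transition state and not ring bias. The C1–C1′ bond is the most congested in the molecule, joining a neopentyl-type ring carbon to a benzylic carbon flanked by two ortho oxygens. The two tertiary alcohols ionise under the Lewis or Brønsted acids normally used for arene formylation and aryl ether cleavage, and the free trihydroxy dialdehyde tolerates neither organometallics nor hydrides, so it must be unveiled last. What makes the key step possible is that C10 and C5 are flanked by C1 and C4: with both oxidised, ring A is 2-methoxy-5-methyl-1,4-benzoquinone (4), with its carbonyls at C1 and C4, its methyl on C10 and its methoxy on C3, and ring B (C6–C9 with the C7 branch) is a 2-substituted butadiene.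

## Retrosynthesis

**30 ⇐ 29 ⇐ 28 (unmasking).** No skeletal bond is cut, only two O–Si and three O–alkyl bonds. The tertiary alcohols are kept as triethylsilyl ethers to the end and released by buffered fluoride, which cannot ionise them. The aryl ethers of 28 are cleaved by thiolate SN2 displacement, because every aryl oxygen is ortho or para to both formyl groups and so leaves as a stabilised phenoxide. Lewis-acid dealkylation is set aside because of the two tertiary C–O bonds.

**28 ⇐ 26 ⇐ 25 ⇐ 24 (two aryl–CHO bonds).** Acid-mediated formylation would be the shortest cut but meets the same tertiary C–O bonds. Bromination of the only two free ring positions, bromine–lithium exchange and a formamide quench do the same job under basic conditions. Phenol 24 is capped as methyl ether 25 first so that no acidic proton interferes.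

**24 ⇐ 20 + two molecules of 21 (the arene is grown, not attached).** Four ring bonds are cut: diazoketone 20 gives a ketene, which takes up ethoxyacetylene 21 twice (via cyclobutenone 23) to give the 2-alkyl-3,5-diethoxyphenol 24. The alternative of joining a ready-made 2,4,6-trioxygenated aryl group to secondary, neopentyl-flanked C1′ offers neither rate nor stereocontrol. An arylacetate in the rearrangement below would be shorter, but it exchanges the roles of the two α-substituents and enolises to one geometry only, so its favoured transition state would give the C1′ epimer. The forward demands are a Wolff shift with retention at C1′ and the polarity-controlled regiochemistry of ketene/ynol ether cycloadditions. These place the alkyl group between two oxygens and leave exactly two free positions.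

**20 ⇐ 18 ⇐ 17 ⇐ 14 (C1–C1′).** The congested bond is cut by an Ireland–Claisen rearrangement of the 3α-(4-methylpentanoate) 14. The α-oxygen at C3 hands its face to C1 in a suprafacial shift, the bond forms intramolecularly, and C1′ follows from the ketene acetal geometry. The C3 oxygen and the C2=C3 alkene then vanish on hydrogenation (17 → 18). Conjugate addition of a branched benzylic nucleophile to enone 10 was considered, but it would be too hindered and blind at C1′.

**14 ⇐ 11 + 12 ⇐ 10 (C3–H and C3–O acyl).** The 3α-alcohol 11 must come from hydride addition to the β face of enone 10, opposite to the axial attack an external hydride prefers. The free 4β-hydroxyl is therefore used to deliver the hydride. Acylation with acid chloride 12 and silylation of the tertiary hydroxyl then give 14.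

**10 ⇐ 8 ⇐ 7 ⇐ 6 (functional-group relay in ring A, C7–H).** Enone 10 is the 1,3-carbonyl transposition product of vinylogous ester 8 (reduction at C1, hydrolysis at C3). Compound 8 comes from 7 by hydrogenation of C7=C8 at the one stage where the other C=C is a deactivated push–pull alkene and the α face is still open. Compound 7 comes from enedione 6 by methyl addition to C4. Each step exploits the difference between the two carbonyls that the methoxy group creates.

**6 ⇐ 3 + 4 (C5–C6 and C9–C10, ring B).** Cutting ring B as a diene removes one ring, the quaternary carbon and the fusion stereocentre at once and leaves two small achiral pieces. The forward reaction must choose the methyl-bearing double bond of 4, orient the diene substituent to C7 and select one quinone face.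

**3 ⇐ 2 ⇐ 1.** The 2-substituted diene 3 is the ethylene–alkyne metathesis product of silyl ether 2, made from commercial alkynol 1.

## Roads not taken

Alternative 1: The cut runs through C5–C10 and C1–C2. An acyclic triene A2 has a 2-silyloxy-1,3-diene at one end, a (Z)-β-methyl enone at the other, four carbons between them, and the C7 stereocentre taken from the chiral pool. Heating would close ring A by intramolecular Diels–Alder cycloaddition and ring B through the tether, giving the trans-octalin silyl enol ether A1.
- Merits: two rings and C1, C5 and C10 arise in one thermal step without a catalyst. C7 never has to be made, the enol ether is a latent C4 ketone, and the C1 carbon substituent arrives with the cycloaddition.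
- Weak points: the (Z)-trisubstituted enone must be made and kept geometrically pure, because the C1/C10 relationship copies it. The trans fusion and the influence of remote C7 rest on a delicate endo/exo balance in a cycloaddition that forms a quaternary carbon. The C1 substituent is only a ketone, so the arene must add to a hindered, enolisable carbonyl and C1′ is then set by deoxygenating a tertiary benzylic alcohol with no controlling element.
- Comparison: in ring-building economy this road is better than the chosen one, and it needs no chiral catalyst. The chosen plan sets against it a cycloaddition whose site, orientation and face are each tied to a recognisable feature, commercial components, and a defined origin for C1′.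

Alternative 2: The cut removes the angular methyl carbon. Et2Zn/CH2I2, delivered by the 4β-hydroxyl, cyclopropanates the tetrasubstituted C5=C10 alkene of the ring-fusion allylic alcohol A4, forming C10–CH2 and C5–CH2 and giving the 5,10-methano alcohol A3. Oxidation and reductive opening of the C5–CH2 bond would then reveal the methyl group and a C4 ketone.
- Merits: hydroxyl-directed cyclopropanation is among the most dependable ways to functionalise a tetrasubstituted alkene on a chosen face. The arene travels as a robust trimethyl ether, so no ring has to be grown.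
- Weak points: the step solves only C10. A4 already contains C1, C1′ and the whole arm, for which this road offers no construction. Three operations are spent on one methyl group. The dissolving-metal opening must choose C5–CH2 over C5–C10 and spare an electron-rich arene and an allylic silyl ether, and C5 must then be protonated to the trans fusion.
- Comparison: in the certainty of its key step and the length of its endgame this road is at least as good as the chosen one, since it needs neither a benzannulation nor an asymmetric catalyst at that point. The chosen plan answers with a C10 methyl that costs nothing because it is part of quinone 4, and with an explicit stereocontrolled source for C1, C1′ and the absolute configuration.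

Alternative 3: The cut is C6–C7. MeAlCl2 activates the C4 ketone of the α-methylene ketone A6, and the trisubstituted alkene of the homoprenyl chain on C10 adds to the exocyclic methylene carbon. Ring B closes through a chair and the cation ends as an isopropenyl group, giving the trans-decalin ketone A5.
- Merits: ring B, equatorial C7 and (on enolate protonation) the trans fusion come from one substrate-controlled step. The isopropenyl group is one hydration from the side-chain carbinol, the C4 ketone is ready for methyl addition, and the arene is already in place.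
- Weak points: A6 must already hold quaternary C10 next to C1 and C1′ in enantiopure form, so the hardest part of the molecule is assumed, not made. A trimethoxyarene and a tertiary cation coexist with a strong Lewis acid, which invites Friedel–Crafts capture and demethylation. C7 is set relative to C10 only by the chair preference of a chain on a quaternary carbon.
- Comparison: this road obtains C7 and C5 without a separate hydrogenation and, like alternative 2, avoids the arene synthesis, and is better on those counts. The chosen plan sets against it that all its Lewis-acid chemistry is over before any acid-sensitive group exists, and that the quaternary carbon and its neighbour come from the catalytic step itself.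

Key step: step 3

Assumption 1: the (R)-oxazaborolidinium catalyst is taken to expose the quinone face that leads to the 10β-methyl series drawn for 5 and 6; should the sense be opposite, the mirror-image catalyst (from the other proline antipode) is used with nothing else changed.

Assumption 2: quinone 4 and acid chloride 12 are bought.

Shorthand: "Dec" = 4α,10β-dimethyl-4β-(triethylsilyloxy)-7β-[2-(triethylsilyloxy)propan-2-yl]-5α-H-decalin-1α-yl.

## Route

Step 1
Reactants: 1 2-methylbut-3-yn-2-ol
Product: 2 triethyl[(2-methylbut-3-yn-2-yl)oxy]silane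
Conditions: Et3SiCl, imidazole, DMAP (cat.), DMF, rt
Reagents that add atoms: chlorotriethylsilane CC[Si](Cl)(CC)CC
Why: Imidazole-promoted silylation of a tertiary propargylic alcohol; the triethylsilyl ether masks the future side-chain carbinol until the last step.

Step 2
Reactants: 2 triethyl[(2-methylbut-3-yn-2-yl)oxy]silane
Product: 3 2-[2-(triethylsilyloxy)propan-2-yl]buta-1,3-diene
Conditions: ethylene (1 atm), second-generation Grubbs catalyst RuCl2(=CHPh)(PCy3)(H2IMes) (5 mol %), toluene, 60 °C
Reagents that add atoms: ethylene C=C
Why: Ethylene–alkyne (enyne) cross-metathesis turns a terminal alkyne into the 2-substituted 1,3-diene; propargylic silyl ethers are standard substrates and no stereocentre arises.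

Step 3
Reactants: 3 2-[2-(triethylsilyloxy)propan-2-yl]buta-1,3-diene; 4 2-methoxy-5-methyl-1,4-benzoquinone
Product: 6 trans-fused 3-methoxy-10β-methyl-7-[2-(triethylsilyloxy)propan-2-yl]-5α-H-decalin-2,7-diene-1,4-dione, via cis-fused adduct 5 (not isolated)
Conditions: (R)-1-(2-methylphenyl)-3,3-diphenyltetrahydro-1H,3H-pyrrolo[1,2-c][1,3,2]oxazaborole (20 mol %), Tf2NH (18 mol %), CH2Cl2, −78 → −40 °C; then DBU (0.5 equiv), −40 °C → rt
Reagents that add atoms: none
Why: This is a Lewis-acid-catalysed enantioselective quinone Diels–Alder reaction followed by base-mediated ring-fusion epimerisation; the closest known chemistry is the oxazaborolidinium-catalysed addition of 2-substituted butadienes to unsymmetrical benzoquinones and the alkali isomerisation of cis methoxytoluquinone–diene adducts. The boron cation binds the more basic carbonyl of 4, the one in vinylogous-ester conjugation with the methoxy group (future C1), which makes the hydrogen-bearing carbon of the methyl-substituted double bond (future C5) the electrophilic terminus, while the methoxy-bearing double bond is switched off as a dienophile. The more nucleophilic terminus of 3, the CH2 on the substituted carbon, therefore bonds to C5 (C5–C6) and the other terminus to the methyl-bearing carbon (C9–C10) in a concerted, asynchronous, suprafacial [4+2] cycloaddition that closes ring B as a cyclohexene with the branch on C7 and not C8. C10 is set by the catalyst, which shields one face of the bound quinone, and C5 is first formed cis to the methyl (adduct 5) simply because the addition is suprafacial. The angular methyl blocks aromatisation, so DBU can only enolise C5–H toward the C4 ketone, and reprotonation gives the trans-fused 6; C5 thus ends under thermodynamic control by C10. Three selectivities are needed: site (secured by the methoxy group), orientation (secured by carbonyl basicity together with the 2-substituent of the diene) and face (secured by the catalyst). Endo/exo selectivity is irrelevant because the diene termini are unsubstituted.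

Step 4
Reactants: 6 trans-fused 3-methoxy-10β-methyl-7-[2-(triethylsilyloxy)propan-2-yl]-5α-H-decalin-2,7-diene-1,4-dione
Product: 7 4β-hydroxy-3-methoxy-4α,10β-dimethyl-7-[2-(triethylsilyloxy)propan-2-yl]-5α-H-decalin-2,7-dien-1-one
Conditions: MeLi, CeCl3, THF, −78 °C
Reagents that add atoms: methyllithium [Li]C
Why: Organocerium 1,2-addition (enolisation of C5–H suppressed) to C4, the ketone-like carbonyl, while C1 is a vinylogous ester next to the quaternary carbon; attack is equatorial from the α face because the axial C10 methyl blocks the β trajectory, giving the axial 4β-alcohol with the new methyl α.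

Step 5
Reactants: 7 4β-hydroxy-3-methoxy-4α,10β-dimethyl-7-[2-(triethylsilyloxy)propan-2-yl]-5α-H-decalin-2,7-dien-1-one
Product: 8 4β-hydroxy-3-methoxy-4α,10β-dimethyl-7β-[2-(triethylsilyloxy)propan-2-yl]-5α-H-decal-2-en-1-one
Conditions: H2 (1 atm), PtO2, EtOAc, rt
Reagents that add atoms: none
Why: Heterogeneous hydrogenation reduces the isolated trisubstituted C7=C8 bond while the push–pull C2=C3 bond of the vinylogous ester stays; hydrogen is delivered to the α face, away from the axial C10 methyl and the 4β-hydroxyl, which places the C7 branch β (equatorial).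

Step 6
Reactants: 8 4β-hydroxy-3-methoxy-4α,10β-dimethyl-7β-[2-(triethylsilyloxy)propan-2-yl]-5α-H-decal-2-en-1-one
Product: 10 4β-hydroxy-4α,10β-dimethyl-7β-[2-(triethylsilyloxy)propan-2-yl]-5α-H-decal-1-en-3-one, via enol ether allylic alcohol 9 (not isolated)
Conditions: LiAlH4, THF, 0 °C; then 0.5 M HCl, THF, 0 °C
Reagents that add atoms: water O
Why: Stork–Danheiser 1,3-carbonyl transposition: 1,2-reduction of the vinylogous ester, then mild acid hydrolysis of the enol ether with loss of the C1 hydroxyl, gives the 1-en-3-one; no stereocentre is touched and the tertiary silyl ether tolerates brief cold dilute acid.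

Step 7
Reactants: 10 4β-hydroxy-4α,10β-dimethyl-7β-[2-(triethylsilyloxy)propan-2-yl]-5α-H-decal-1-en-3-one
Product: 11 4α,10β-dimethyl-7β-[2-(triethylsilyloxy)propan-2-yl]-5α-H-decal-1-ene-3α,4β-diol
Conditions: Me4NBH(OAc)3, MeCN–AcOH, −30 → 0 °C
Reagents that add atoms: none
Why: Hydroxyl-directed triacetoxyborohydride reduction: ligand exchange puts boron on the 4β-oxygen and hydride is delivered intramolecularly to the β face of C3, giving the trans (3α,4β) diol; the reagent is too weak to reduce the enone intermolecularly, so 1,2-selectivity follows.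

Step 8
Reactants: 11 4α,10β-dimethyl-7β-[2-(triethylsilyloxy)propan-2-yl]-5α-H-decal-1-ene-3α,4β-diol; 12 4-methylpentanoyl chloride
Product: 14 3α-(4-methylpentanoyloxy)-4α,10β-dimethyl-4β-(triethylsilyloxy)-7β-[2-(triethylsilyloxy)propan-2-yl]-5α-H-decal-1-ene, via hydroxy ester 13 (not isolated)
Conditions: pyridine, DMAP, CH2Cl2, 0 °C → rt; then 2,6-lutidine, Et3SiOTf, 0 °C → rt
Reagents that add atoms: triethylsilyl trifluoromethanesulfonate CC[Si](CC)(CC)OS(=O)(=O)C(F)(F)F
Why: DMAP-catalysed acylation takes only the secondary allylic hydroxyl; the hindered axial tertiary hydroxyl is then capped in the same flask by the more reactive silyl triflate.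

Step 9
Reactants: 14 3α-(4-methylpentanoyloxy)-4α,10β-dimethyl-4β-(triethylsilyloxy)-7β-[2-(triethylsilyloxy)propan-2-yl]-5α-H-decal-1-ene
Product: 17 (2R)-4-methyl-2-(2,3-didehydro-Dec)pentanoic acid (C2=C3 alkene; C1 α-substituted), via (Z)-silyl ketene acetal 15 (not isolated), via trimethylsilyl ester 16 (not isolated)
Conditions: LiN(iPr)2, THF–DMPU, −78 °C; Me3SiCl; −78 → 65 °C; then MeOH–H2O
Reagents that add atoms: none
Why: Ireland–Claisen rearrangement: enolisation in THF–DMPU gives the (Z)-silyl ketene acetal, whose [3,3] shift is suprafacial on the α face (C3–O broken, C1–C1′ made) through the boat-like transition state usual for cyclohex-2-enyl esters, with the isobutyl chain pointing away from the decalin and only hydrogen over ring A; this sets C1 (α) and C1′ (R) together.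

Step 10
Reactants: 17 (2R)-4-methyl-2-(2,3-didehydro-Dec)pentanoic acid
Product: 18 (2R)-2-(Dec)-4-methylpentanoic acid
Conditions: H2 (1 atm), Pd/C, EtOAc, rt
Reagents that add atoms: none
Why: Catalytic hydrogenation of the cis-disubstituted ring alkene; no stereocentre is formed and the acid and silyl ethers are untouched.

Step 11
Reactants: 18 (2R)-2-(Dec)-4-methylpentanoic acid
Product: 20 (3R)-1-diazo-3-(Dec)-5-methylhexan-2-one, via acid chloride 19 (not isolated)
Conditions: Me2C=C(Cl)NMe2, CH2Cl2, 0 °C → rt; then CH2N2 (excess), Et2O, 0 °C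
Reagents that add atoms: diazomethane C=[N+]=[N-]
Why: First half of an Arndt–Eistert sequence: the neutral chloroenamine reagent forms the acid chloride without free HCl, and acylation of excess diazomethane in the absence of amine base avoids ketene formation and hence epimerisation at C1′.

Step 12
Reactants: 20 (3R)-1-diazo-3-(Dec)-5-methylhexan-2-one; 21 ethoxyacetylene (two molecules are incorporated)
Product: 24 2-[(1R)-1-(Dec)-3-methylbutyl]-3,5-diethoxyphenol, via alkylketene 22 (not isolated), via 3-ethoxycyclobutenone 23 (not isolated)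
Conditions: hν (Hg lamp, Pyrex), 21 (excess), toluene, rt; then 85 °C, sealed tube
Reagents that add atoms: none
Why: Photochemical Wolff rearrangement (C1′ migrates with retention) gives the alkylketene, which adds the ynol ether in a regioselective [2+2] (ketene carbonyl carbon to the alkyne CH) to give the 4-alkyl-3-ethoxycyclobutenone; heating then starts the Danheiser benzannulation (4π opening to a vinylketene, [2+2] with a second ynol ether, 4π opening, 6π closure, tautomerisation), which places the alkyl group between OH and OEt.

Step 13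
Reactants: 24 2-[(1R)-1-(Dec)-3-methylbutyl]-3,5-diethoxyphenol
Product: 25 2-[(1R)-1-(Dec)-3-methylbutyl]-1,5-diethoxy-3-methoxybenzene
Conditions: MeI, K2CO3, acetone, 50 °C
Reagents that add atoms: iodomethane CI
Why: Williamson O-methylation removes the acidic phenol proton before the organolithium step; the methyl ether is cleaved in step 16 together with the ethyl ethers.

Step 14
Reactants: 25 2-[(1R)-1-(Dec)-3-methylbutyl]-1,5-diethoxy-3-methoxybenzene
Product: 26 1-[(1R)-1-(Dec)-3-methylbutyl]-3,5-dibromo-4,6-diethoxy-2-methoxybenzene
Conditions: NBS (2.1 equiv), MeCN, 0 °C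
Reagents that add atoms: N-bromosuccinimide O=C1CCC(=O)N1Br
Why: Electrophilic aromatic bromination of a trialkoxyarene; only two ring positions are free, each flanked by two alkoxy groups, so the regiochemistry is fixed.

Step 15
Reactants: 26 1-[(1R)-1-(Dec)-3-methylbutyl]-3,5-dibromo-4,6-diethoxy-2-methoxybenzene
Product: 28 5-[(1R)-1-(Dec)-3-methylbutyl]-2,4-diethoxy-6-methoxybenzene-1,3-dicarbaldehyde, via dilithioarene 27 (not isolated)
Conditions: t-BuLi (4.4 equiv), THF, −78 °C; DMF; H2O
Reagents that add atoms: N,N-dimethylformamide CN(C)C=O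
Why: Twofold bromine–lithium exchange (two t-BuLi per bromine) and Bouveault-type formylation with DMF; the basic conditions leave both tertiary silyl ethers intact, which acid-mediated formylations would not.

Step 16
Reactants: 28 5-[(1R)-1-(Dec)-3-methylbutyl]-2,4-diethoxy-6-methoxybenzene-1,3-dicarbaldehyde
Product: 29 5-[(1R)-1-(Dec)-3-methylbutyl]-2,4,6-trihydroxybenzene-1,3-dicarbaldehyde
Conditions: NaSEt (excess), DMF, 120 °C; then cold 1 M HCl
Reagents that add atoms: none
Why: SN2 O-dealkylation by thiolate; each aryl ether oxygen is ortho or para to both formyl groups, so the phenoxide leaving groups are stabilised like vinylogous carboxylates, and no Lewis acid touches the tertiary C–O bonds.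

Step 17
Reactants: 29 5-[(1R)-1-(Dec)-3-methylbutyl]-2,4,6-trihydroxybenzene-1,3-dicarbaldehyde
Product: 30 target: 5-[(1R)-1-[4β-hydroxy-7β-(2-hydroxypropan-2-yl)-4α,10β-dimethyl-5α-H-decalin-1α-yl]-3-methylbutyl]-2,4,6-trihydroxybenzene-1,3-dicarbaldehyde
Conditions: HF·pyridine, pyridine–THF, 0 °C → rt
Reagents that add atoms: none
Why: Fluoride-mediated cleavage of both tertiary triethylsilyl ethers under buffered, non-ionising conditions releases the target without risk to the tertiary alcohols or the hydroxy aldehydes.

## Compound list

1 | 2-methylbut-3-yn-2-ol | CC(C)(O)C#C | starting material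
2 | triethyl[(2-methylbut-3-yn-2-yl)oxy]silane | CC[Si](CC)(CC)OC(C)(C)C#C | intermediate
3 | 2-[2-(triethylsilyloxy)propan-2-yl]buta-1,3-diene | C=CC(=C)C(C)(C)O[Si](CC)(CC)CC | intermediate
4 | 2-methoxy-5-methyl-1,4-benzoquinone | COC1=CC(=O)C(C)=CC1=O | starting material
5 | cis-fused adduct (5β-H, 10β-methyl), not isolated | O=C1C=C(OC)C(=O)[C@@H]2CC(C(C)(C)O[Si](CC)(CC)CC)=CC[C@]12C | intermediate
6 | trans-fused 3-methoxy-10β-methyl-7-[2-(triethylsilyloxy)propan-2-yl]-5α-H-decalin-2,7-diene-1,4-dione | O=C1C=C(OC)C(=O)[C@H]2CC(C(C)(C)O[Si](CC)(CC)CC)=CC[C@]12C | intermediate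
7 | 4β-hydroxy-3-methoxy-4α,10β-dimethyl-7-[2-(triethylsilyloxy)propan-2-yl]-5α-H-decalin-2,7-dien-1-one | O=C1C=C(OC)[C@@](C)(O)[C@H]2CC(C(C)(C)O[Si](CC)(CC)CC)=CC[C@]12C | intermediate
8 | 4β-hydroxy-3-methoxy-4α,10β-dimethyl-7β-[2-(triethylsilyloxy)propan-2-yl]-5α-H-decal-2-en-1-one | O=C1C=C(OC)[C@@](C)(O)[C@H]2C[C@@H](C(C)(C)O[Si](CC)(CC)CC)CC[C@]12C | intermediate
9 | 3-methoxy-4α,10β-dimethyl-7β-[2-(triethylsilyloxy)propan-2-yl]-5α-H-decal-2-ene-1β,4β-diol, not isolated (C1 configuration without consequence) | O[C@H]1C=C(OC)[C@@](C)(O)[C@H]2C[C@@H](C(C)(C)O[Si](CC)(CC)CC)CC[C@]12C | intermediate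
10 | 4β-hydroxy-4α,10β-dimethyl-7β-[2-(triethylsilyloxy)propan-2-yl]-5α-H-decal-1-en-3-one | C1=CC(=O)[C@@](C)(O)[C@H]2C[C@@H](C(C)(C)O[Si](CC)(CC)CC)CC[C@]12C | intermediate
11 | 4α,10β-dimethyl-7β-[2-(triethylsilyloxy)propan-2-yl]-5α-H-decal-1-ene-3α,4β-diol | C1=C[C@H](O)[C@@](C)(O)[C@H]2C[C@@H](C(C)(C)O[Si](CC)(CC)CC)CC[C@]12C | intermediate
12 | 4-methylpentanoyl chloride | CC(C)CCC(=O)Cl | starting material
13 | 3α-(4-methylpentanoyloxy) 4β-alcohol, not isolated | C1=C[C@H](OC(=O)CCC(C)C)[C@@](C)(O)[C@H]2C[C@@H](C(C)(C)O[Si](CC)(CC)CC)CC[C@]12C | intermediate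
14 | 3α-(4-methylpentanoyloxy)-4α,10β-dimethyl-4β-(triethylsilyloxy)-7β-[2-(triethylsilyloxy)propan-2-yl]-5α-H-decal-1-ene | C1=C[C@H](OC(=O)CCC(C)C)[C@@](C)(O[Si](CC)(CC)CC)[C@H]2C[C@@H](C(C)(C)O[Si](CC)(CC)CC)CC[C@]12C | intermediate
15 | (Z)-O-trimethylsilyl ketene acetal of 14, not isolated | C1=C[C@H](O/C(O[Si](C)(C)C)=C/CC(C)C)[C@@](C)(O[Si](CC)(CC)CC)[C@H]2C[C@@H](C(C)(C)O[Si](CC)(CC)CC)CC[C@]12C | intermediate
16 | trimethylsilyl ester of 17, not isolated | CC(C)C[C@@H](C(=O)O[Si](C)(C)C)[C@@H]1C=C[C@@](C)(O[Si](CC)(CC)CC)[C@H]2C[C@@H](C(C)(C)O[Si](CC)(CC)CC)CC[C@]12C | intermediate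
17 | (2R)-4-methyl-2-(2,3-didehydro-Dec)pentanoic acid | CC(C)C[C@@H](C(=O)O)[C@@H]1C=C[C@@](C)(O[Si](CC)(CC)CC)[C@H]2C[C@@H](C(C)(C)O[Si](CC)(CC)CC)CC[C@]12C | intermediate
18 | (2R)-2-(Dec)-4-methylpentanoic acid | CC(C)C[C@@H](C(=O)O)[C@@H]1CC[C@@](C)(O[Si](CC)(CC)CC)[C@H]2C[C@@H](C(C)(C)O[Si](CC)(CC)CC)CC[C@]12C | intermediate
19 | acid chloride of 18, not isolated | CC(C)C[C@@H](C(=O)Cl)[C@@H]1CC[C@@](C)(O[Si](CC)(CC)CC)[C@H]2C[C@@H](C(C)(C)O[Si](CC)(CC)CC)CC[C@]12C | intermediate
20 | (3R)-1-diazo-3-(Dec)-5-methylhexan-2-one | CC(C)C[C@@H](C(=O)C=[N+]=[N-])[C@@H]1CC[C@@](C)(O[Si](CC)(CC)CC)[C@H]2C[C@@H](C(C)(C)O[Si](CC)(CC)CC)CC[C@]12C | intermediate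
21 | ethoxyacetylene | CCOC#C | starting material
22 | alkylketene [(1-(Dec)-3-methylbutyl)ketene], not isolated | CC(C)C[C@@H](C=C=O)[C@@H]1CC[C@@](C)(O[Si](CC)(CC)CC)[C@H]2C[C@@H](C(C)(C)O[Si](CC)(CC)CC)CC[C@]12C | intermediate
23 | 3-ethoxy-4-[1-(Dec)-3-methylbutyl]cyclobut-2-en-1-one (both C4 epimers), not isolated | CC(C)C[C@@H](C1C(=O)C=C1OCC)[C@@H]1CC[C@@](C)(O[Si](CC)(CC)CC)[C@H]2C[C@@H](C(C)(C)O[Si](CC)(CC)CC)CC[C@]12C | intermediate
24 | 2-[(1R)-1-(Dec)-3-methylbutyl]-3,5-diethoxyphenol | CC(C)C[C@@H](c1c(O)cc(OCC)cc1OCC)[C@@H]1CC[C@@](C)(O[Si](CC)(CC)CC)[C@H]2C[C@@H](C(C)(C)O[Si](CC)(CC)CC)CC[C@]12C | intermediate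
25 | 2-[(1R)-1-(Dec)-3-methylbutyl]-1,5-diethoxy-3-methoxybenzene | CC(C)C[C@@H](c1c(OC)cc(OCC)cc1OCC)[C@@H]1CC[C@@](C)(O[Si](CC)(CC)CC)[C@H]2C[C@@H](C(C)(C)O[Si](CC)(CC)CC)CC[C@]12C | intermediate
26 | 1-[(1R)-1-(Dec)-3-methylbutyl]-3,5-dibromo-4,6-diethoxy-2-methoxybenzene | CC(C)C[C@@H](c1c(OC)c(Br)c(OCC)c(Br)c1OCC)[C@@H]1CC[C@@](C)(O[Si](CC)(CC)CC)[C@H]2C[C@@H](C(C)(C)O[Si](CC)(CC)CC)CC[C@]12C | intermediate
27 | 3,5-dilithio analogue of 26, not isolated | CC(C)C[C@@H](c1c(OC)c([Li])c(OCC)c([Li])c1OCC)[C@@H]1CC[C@@](C)(O[Si](CC)(CC)CC)[C@H]2C[C@@H](C(C)(C)O[Si](CC)(CC)CC)CC[C@]12C | intermediate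
28 | 5-[(1R)-1-(Dec)-3-methylbutyl]-2,4-diethoxy-6-methoxybenzene-1,3-dicarbaldehyde | CC(C)C[C@@H](c1c(OC)c(C=O)c(OCC)c(C=O)c1OCC)[C@@H]1CC[C@@](C)(O[Si](CC)(CC)CC)[C@H]2C[C@@H](C(C)(C)O[Si](CC)(CC)CC)CC[C@]12C | intermediate
29 | 5-[(1R)-1-(Dec)-3-methylbutyl]-2,4,6-trihydroxybenzene-1,3-dicarbaldehyde | CC(C)C[C@@H](c1c(O)c(C=O)c(O)c(C=O)c1O)[C@@H]1CC[C@@](C)(O[Si](CC)(CC)CC)[C@H]2C[C@@H](C(C)(C)O[Si](CC)(CC)CC)CC[C@]12C | intermediate
30 | 5-[(1R)-1-[4β-hydroxy-7β-(2-hydroxypropan-2-yl)-4α,10β-dimethyl-5α-H-decalin-1α-yl]-3-methylbutyl]-2,4,6-trihydroxybenzene-1,3-dicarbaldehyde | CC(C)C[C@@H](c1c(O)c(C=O)c(O)c(C=O)c1O)[C@@H]1CC[C@@](C)(O)[C@H]2C[C@@H](C(C)(C)O)CC[C@]12C | target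

## Step count and least certain steps

Total: 17 steps. Longest linear sequence: 17 steps (1 → 30); compounds 4, 12 and 21 enter directly.

**Step 3 (key step).** The most likely failures are insufficient facial discrimination by the catalyst for this bulky, only weakly polarised diene, leakage to the C8-substituted orientation, acid-promoted ionisation of the tertiary allylic silyl ether of 3, and an epimerisation equilibrium that stops short of complete trans fusion (the cis portion would be recycled through base). Fallback: setting out from 3 and 4, the cycloaddition is run without a chiral catalyst (thermally in toluene, or with BF3·OEt2 at low temperature) and epimerised to racemic 6, which is taken through steps 4–7. Racemic 11 is then esterified at the 3α-hydroxyl with (S)-2-methoxy-2-phenylacetic acid (DCC, DMAP) and the diastereomeric esters are separated. The ester of the wanted series, the 3α-[(S)-2-methoxy-2-phenylacetate] of 11 F1, is saponified (LiOH, THF–H2O), and the route is rejoined at 11.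

**Step 7.** Ligand exchange at the hindered axial tertiary hydroxyl may be slow, so that hydride arrives intermolecularly (axial attack from the α face, giving the 3β-epimer, or conjugate reduction) or not at all. Fallback: setting out from 10, the tertiary hydroxyl is silylated with chlorodimethylsilane (Et3N, DMAP) to the 4β-(dimethylsilyl) ether of 10 F2. Catalytic Bu4NF then triggers intramolecular hydrosilylation, the Si–H being delivered from the β face to which it is tethered, and aqueous fluoride work-up returns the route to 11.

**Step 9.** The boat/chair preference of the rearrangement or the Z-selectivity of enolisation may erode, which would scramble C1′; alternatively, bond formation at neopentyl-type C1 may be slow enough for the ketene acetal to decompose. Fallback: setting out from 11, acetyl chloride replaces 12 in step 8 to give the 3α-acetate 4β-triethylsilyl ether F3, whose Ireland–Claisen rearrangement (no α-stereocentre, less hindered) gives the C1α-acetic acid F4. Pivaloyl chloride activation and coupling with lithiated (R)-4-benzyl-oxazolidin-2-one give the imide F5. Enolisation with NaN(SiMe3)2 and alkylation with 3-bromo-2-methylpropene give the methallylated imide F6, the auxiliary now controlling C1′. LiOH/H2O2 releases the methallyl acid F7, and hydrogenation (H2, Pd/C) of both C=C bonds rejoins the route at 18.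

**Step 12.** In the photochemical stage, carbene-derived side reactions and ketene dimerisation may compete with capture by 21; in the thermal stage, ring opening of the 3-alkoxycyclobutenone may be slow relative to decomposition of 21. Fallback: setting out from 20, a silver benzoate (PhCO2Ag)-catalysed Wolff rearrangement in aqueous THF completes the Arndt–Eistert homologation to the homologous acid F8, which the chloroenamine reagent converts into the acid chloride F9. Dehydrochlorination with Et3N in the presence of 21 generates ketene 22 under classical conditions and gives cyclobutenone 23. This is now isolated and heated with 21 in a separate operation to reach 24.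

**Step 16.** SN2 attack at ethyl carbon is much slower than at methyl, and it becomes slower still as phenoxide charges build up; the forcing conditions then needed may damage the formyl groups (thiolate addition, substitution at the ring). Fallback: setting out from 20, step 12 is run with methoxyacetylene F10 (made in one step from chloroacetaldehyde dimethyl acetal and NaNH2) to give the 3,5-dimethoxyphenol F11. Steps 13–15 then give the trimethyl ether F12, the dibromide F13 and the trimethoxy dialdehyde F14. Its three methyl ethers are cleaved by NaSEt under much milder conditions, and the route is rejoined at 29.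

## Further compounds

F1 | step 3 | 3α-[(S)-2-methoxy-2-phenylacetate] of 11 | C1=C[C@H](OC(=O)[C@@H](OC)c3ccccc3)[C@@](C)(O)[C@H]2C[C@@H](C(C)(C)O[Si](CC)(CC)CC)CC[C@]12C
F2 | step 7 | 4β-(dimethylsilyl) ether of 10 | C1=CC(=O)[C@@](C)(O[SiH](C)C)[C@H]2C[C@@H](C(C)(C)O[Si](CC)(CC)CC)CC[C@]12C
F3 | step 9 | 3α-acetoxy-4α,10β-dimethyl-4β-(triethylsilyloxy)-7β-[2-(triethylsilyloxy)propan-2-yl]-5α-H-decal-1-ene | C1=C[C@H](OC(C)=O)[C@@](C)(O[Si](CC)(CC)CC)[C@H]2C[C@@H](C(C)(C)O[Si](CC)(CC)CC)CC[C@]12C
F4 | step 9 | 2-(2,3-didehydro-Dec)acetic acid | OC(=O)C[C@@H]1C=C[C@@](C)(O[Si](CC)(CC)CC)[C@H]2C[C@@H](C(C)(C)O[Si](CC)(CC)CC)CC[C@]12C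
F5 | step 9 | (R)-4-benzyl-3-[2-(2,3-didehydro-Dec)acetyl]oxazolidin-2-one | O=C(C[C@@H]1C=C[C@@](C)(O[Si](CC)(CC)CC)[C@H]2C[C@@H](C(C)(C)O[Si](CC)(CC)CC)CC[C@]12C)N1[C@H](Cc2ccccc2)COC1=O
F6 | step 9 | (R)-4-benzyl-3-[(2R)-2-(2,3-didehydro-Dec)-4-methylpent-4-enoyl]oxazolidin-2-one | C=C(C)C[C@@H](C(=O)N1[C@H](Cc2ccccc2)COC1=O)[C@@H]1C=C[C@@](C)(O[Si](CC)(CC)CC)[C@H]2C[C@@H](C(C)(C)O[Si](CC)(CC)CC)CC[C@]12C
F7 | step 9 | (2R)-2-(2,3-didehydro-Dec)-4-methylpent-4-enoic acid | C=C(C)C[C@@H](C(=O)O)[C@@H]1C=C[C@@](C)(O[Si](CC)(CC)CC)[C@H]2C[C@@H](C(C)(C)O[Si](CC)(CC)CC)CC[C@]12C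
F8 | step 12 | (3S)-3-(Dec)-5-methylhexanoic acid | CC(C)C[C@@H](CC(=O)O)[C@@H]1CC[C@@](C)(O[Si](CC)(CC)CC)[C@H]2C[C@@H](C(C)(C)O[Si](CC)(CC)CC)CC[C@]12C
F9 | step 12 | (3S)-3-(Dec)-5-methylhexanoyl chloride | CC(C)C[C@@H](CC(=O)Cl)[C@@H]1CC[C@@](C)(O[Si](CC)(CC)CC)[C@H]2C[C@@H](C(C)(C)O[Si](CC)(CC)CC)CC[C@]12C
F10 | step 16 | methoxyacetylene | COC#C
F11 | step 16 | 2-[(1R)-1-(Dec)-3-methylbutyl]-3,5-dimethoxyphenol | CC(C)C[C@@H](c1c(O)cc(OC)cc1OC)[C@@H]1CC[C@@](C)(O[Si](CC)(CC)CC)[C@H]2C[C@@H](C(C)(C)O[Si](CC)(CC)CC)CC[C@]12C
F12 | step 16 | 2-[(1R)-1-(Dec)-3-methylbutyl]-1,3,5-trimethoxybenzene | CC(C)C[C@@H](c1c(OC)cc(OC)cc1OC)[C@@H]1CC[C@@](C)(O[Si](CC)(CC)CC)[C@H]2C[C@@H](C(C)(C)O[Si](CC)(CC)CC)CC[C@]12C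
F13 | step 16 | 1-[(1R)-1-(Dec)-3-methylbutyl]-3,5-dibromo-2,4,6-trimethoxybenzene | CC(C)C[C@@H](c1c(OC)c(Br)c(OC)c(Br)c1OC)[C@@H]1CC[C@@](C)(O[Si](CC)(CC)CC)[C@H]2C[C@@H](C(C)(C)O[Si](CC)(CC)CC)CC[C@]12C
F14 | step 16 | 5-[(1R)-1-(Dec)-3-methylbutyl]-2,4,6-trimethoxybenzene-1,3-dicarbaldehyde | CC(C)C[C@@H](c1c(OC)c(C=O)c(OC)c(C=O)c1OC)[C@@H]1CC[C@@](C)(O[Si](CC)(CC)CC)[C@H]2C[C@@H](C(C)(C)O[Si](CC)(CC)CC)CC[C@]12C
A1 | alternative 1 | trans-fused octalin tert-butyldimethylsilyl enol ether (C3=C4) with 1-(3-methylbutanoyl) trans to the C10 methyl and 7-isopropenyl | CC(C)CC(=O)[C@@H]1CC=C(O[Si](C)(C)C(C)(C)C)[C@H]2C[C@@H](C(C)=C)CC[C@]12C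
A2 | alternative 1 | acyclic (Z)-enone 2-silyloxydiene triene precursor | C=C/C(O[Si](C)(C)C(C)(C)C)=C/C[C@@H](C(C)=C)CC/C(C)=C\C(=O)CC(C)C
A3 | alternative 2 | 5,10-methano decalin-4β-ol with β-methylene, 1α-arylalkyl arm and C7=C8 | CC(C)C[C@@H](c1c(OC)cc(OC)cc1OC)[C@@H]1CC[C@@H](O)[C@]23C[C@@]13CC=C(C(C)(C)O[Si](CC)(CC)CC)C2
A4 | alternative 2 | ring-fusion allylic alcohol (C5=C10, 4β-OH) precursor | CC(C)C[C@@H](c1c(OC)cc(OC)cc1OC)[C@@H]1CC[C@@H](O)C2=C1CC=C(C(C)(C)O[Si](CC)(CC)CC)C2
A5 | alternative 3 | trans-decalin-4-one with equatorial 7β-isopropenyl and 1α-arylalkyl arm | CC(C)C[C@@H](c1c(OC)cc(OC)cc1OC)[C@@H]1CCC(=O)[C@H]2C[C@@H](C(C)=C)CC[C@]12C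
A6 | alternative 3 | ring A α-methylene ketone with C10 methyl and homoprenyl chain | CC(C)C[C@@H](c1c(OC)cc(OC)cc1OC)[C@@H]1CCC(=O)C(=C)[C@]1(C)CCC=C(C)C
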